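**Plan**

1. The target is numbered as a 4,6-dioxatricyclo[5.4.0.0(1,5)]undec-9-ene (C1 spiro carbon, C3 carbinol carbon with the isopropenyl group, C5 acetal carbon, C7 methyl carbinol carbon, C8 CHBr, C10 CBr, C11 CMe2). The retrosynthesis cuts, in this order: C8–Br (alcohol, inversion); the oxetane bond C5–O6 (lactol plus tertiary hydroxyl); C7–CH3 (Grignard on a ketone); then together one C11–CH3 bond and the C8–O bond, which leads back to a spiro γ-lactone 2,4-cyclohexadienone; finally C1–C2 and O4–C5 (cyclic β-keto ester plus oxirane).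
2. Forward, the carbocycle is made first (ethyl acetoacetate and crotonaldehyde, the dihydro form of a 6-methylsalicylate), then the γ-lactone and with it the spiro carbon (oxirane opening and lactonisation). γ-Bromination and dehydrogenation give the bromodienone; the key methylation–hydroxylation, methyl addition to the ketone and reduction to the lactol follow; the oxetane is the last ring and the secondary bromide the last bond.
3. The key step rests on the spiro carbon C1. It is quaternary, belongs to both the lactone ring and the six-membered ring, and lies between the ketone carbon and the methyl-bearing sp2 carbon, so the carbocycle can neither aromatise nor enolise and stays a linear dienone O=C7–C8=C9–C10(Br)=C11(CH3). Its δ-carbon C11 takes the second methyl, its α-carbon C8 takes oxygen, its γ-bromine is already the vinylic C10–Br, and the lactone carbonyl on C1 (the later C5) tells the two faces apart.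
4. Stereochemistry: C3 comes from a resolved oxirane. C1 comes from alkylation anti to a temporary methyl-bearing stereocentre (the later C11), set by an organocatalytic Michael addition and erased on dehydrogenation. C8 comes from face-selective hydroxylation of the dienolate followed by SN2 inversion, C7 from chelation-controlled Grignard addition, and C5 from the enforced cis fusion of the oxetane.

Key step: step 7

Locants in the names of the spirocyclic intermediates follow 2-oxaspiro[4.5]decane numbering (C1 lactone carbonyl, C3 carbinol carbon, C5 spiro carbon, C6 ketone carbon, C7 α-, C8 β-, C9 γ- and C10 δ-carbon).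

Assumption: the usual sense of induction is taken for both catalysts, i.e. (S,S)-(salen)Co(OAc) hydrolyses the (R)-oxirane and the (R)-prolinol silyl ether gives the (6S) methyl centre; should either sense be reversed on these substrates, the antipodal catalyst would be used.

**Route**

Step 1
Reactants: 1 methacrolein
Product: 2 rac-2-(prop-1-en-2-yl)oxirane
Conditions: Me3S+ I−, KOt-Bu, DMSO–THF, 0 °C → rt; distillation
Reagents that add atoms: trimethylsulfonium iodide, C[S+](C)C.[I-]
Why: Corey–Chaykovsky epoxidation, in which the sulfonium ylide adds to the aldehyde carbonyl of the enal (1,2) and closes to the oxirane, obtained as the racemate.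

Step 2
Reactants: 2 rac-2-(prop-1-en-2-yl)oxirane
Product: 3 (2S)-2-(prop-1-en-2-yl)oxirane
Conditions: (S,S)-(salen)Co(OAc) [salen = N,N'-bis(3,5-di-tert-butylsalicylidene)cyclohexane-1,2-diamine dianion] (0.5 mol %), H2O (0.55 equiv), neat, 0 °C → rt; distillation from the diol
Reagents that add atoms: none
Why: Hydrolytic kinetic resolution, in which the chiral cobalt complex should hydrolyse the (R)-oxirane at its terminal carbon much faster than the (S)-oxirane, which is left behind and fixes the later C3 centre.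

Step 3
Reactants: 4 ethyl acetoacetate; 5 (E)-but-2-enal (crotonaldehyde)
Product: 7 ethyl (6S)-6-methyl-2-oxocyclohex-3-ene-1-carboxylate, via Michael adduct 6 (not isolated)
Conditions: (R)-2-[diphenyl(trimethylsilyloxy)methyl]pyrrolidine (10 mol %), PhCO2H (10 mol %), toluene, rt; then p-TsOH·H2O (20 mol %), 40 °C
Reagents that add atoms: none
Why: Iminium-activated Michael addition of the β-keto ester to the enal followed by acid-promoted intramolecular aldol condensation; the bulky silyloxydiphenylmethyl group of the catalyst shields one face of the iminium ion and so sets the methyl-bearing carbon C6 as (S).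

Step 4
Reactants: 7 ethyl (6S)-6-methyl-2-oxocyclohex-3-ene-1-carboxylate; 3 (2S)-2-(prop-1-en-2-yl)oxirane
Product: 9 (3R,5S,10S)-10-methyl-3-(prop-1-en-2-yl)-2-oxaspiro[4.5]dec-7-ene-1,6-dione, via hydroxy keto ester 8 (not isolated)
Conditions: NaOEt (0.3 equiv), EtOH, 0 → 45 °C
Reagents that add atoms: none
Why: Alkylation of a β-keto ester enolate by an oxirane at its terminal carbon (SN2) and lactonisation of the alkoxide onto the ethyl ester (5-exo-trig, so catalytic base suffices); the electrophile should approach anti to the pseudo-axial C6 methyl group (allylic strain with the ester), which sets the spiro carbon, while the carbinol centre of 3 is not touched.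

Step 5
Reactants: 9 (3R,5S,10S)-10-methyl-3-(prop-1-en-2-yl)-2-oxaspiro[4.5]dec-7-ene-1,6-dione
Product: 11 (3R,5S,10R)-9-bromo-10-methyl-3-(prop-1-en-2-yl)-2-oxaspiro[4.5]dec-7-ene-1,6-dione, via silyl dienol ether 10 (not isolated)
Conditions: Me3SiOTf, Et3N, CH2Cl2, 0 °C; then NBS, THF, −78 °C
Reagents that add atoms: N-bromosuccinimide, O=C1CCC(=O)N1Br
Why: Soft enolisation can only remove a γ-proton because the α'-carbon is quaternary, and N-bromosuccinimide should brominate the γ-terminus of the 2-silyloxy diene (as with steroidal dienol ethers) far faster than it attacks the isopropenyl group; the new C9 stereocentre is lost in step 6.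

Step 6
Reactants: 11 (3R,5S,10R)-9-bromo-10-methyl-3-(prop-1-en-2-yl)-2-oxaspiro[4.5]dec-7-ene-1,6-dione
Product: 13 (3R,5S)-9-bromo-10-methyl-3-(prop-1-en-2-yl)-2-oxaspiro[4.5]deca-7,9-diene-1,6-dione, via bromo silyl dienol ether 12 (not isolated)
Conditions: Me3SiOTf, Et3N, CH2Cl2, 0 °C; then DDQ, 2,4,6-collidine, benzene, rt
Reagents that add atoms: none
Why: Dehydrogenation of a silyl dienol ether by DDQ (loss of the C10 hydrogen as hydride, then of the silyl group) gives the linear dienone, the only unsaturated ketone possible because the spiro carbon is quaternary; the temporary C10 stereocentre disappears here.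

Step 7
Reactants: 13 (3R,5S)-9-bromo-10-methyl-3-(prop-1-en-2-yl)-2-oxaspiro[4.5]deca-7,9-diene-1,6-dione
Product: 15 (3R,5S,7R)-9-bromo-7-hydroxy-10,10-dimethyl-3-(prop-1-en-2-yl)-2-oxaspiro[4.5]dec-8-ene-1,6-dione, via lithium dienolate 14 (not isolated)
Conditions: Me2CuLi (1.5 equiv, from MeLi and CuBr·SMe2), Et2O–THF, −78 → −40 °C; then 2-(phenylsulfonyl)-3-phenyloxaziridine (2 equiv), THF, −78 °C; AcOH, then aq NH4Cl
Reagents that add atoms: lithium dimethylcuprate, [Li+].C[Cu-]C; trans-2-(phenylsulfonyl)-3-phenyloxaziridine, O=S(=O)(c1ccccc1)N1OC1c1ccccc1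
Why: The cuprate forms a π-complex with the dienone and transfers methyl to the δ-carbon C10 (1,6-addition), giving the lithium dienolate 14, whose α-carbon C7 then takes the electrophilic oxygen of the N-sulfonyloxaziridine. The closest known reaction type is the 1,6-addition of lithium dialkylcuprates to linear 2,4-dienones and dienoates, combined with oxaziridine hydroxylation of the enolate so formed. No ring is closed. The one new stereocentre, C7, is controlled by the spiro carbon: the oxidant should enter on the face carrying the lactone carbonyl, which is the smaller of the two spiro substituents and can hold lithium in a chelate with the enolate oxygen, anti to the lactone CH2. The step needs δ- over β-attack and α- over γ-oxidation: the bromine on C9 stabilises the extended dienolate that only δ-attack produces and hinders C8, the quaternary spiro carbon rules out aromatisation and any competing enolisation, and the γ-carbon of 14 bears bromine next to the new quaternary carbon, so oxygen should go to C7.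

Step 8
Reactants: 15 (3R,5S,7R)-9-bromo-7-hydroxy-10,10-dimethyl-3-(prop-1-en-2-yl)-2-oxaspiro[4.5]dec-8-ene-1,6-dione
Product: 16 (3R,5S,6S,7R)-9-bromo-6,7-dihydroxy-6,10,10-trimethyl-3-(prop-1-en-2-yl)-2-oxaspiro[4.5]dec-8-en-1-one
Conditions: MeMgBr (3 equiv), Et2O–CH2Cl2, −78 → −20 °C; aq NH4Cl
Reagents that add atoms: methylmagnesium bromide, C[Mg]Br
Why: Chelation-controlled Grignard addition: the magnesium alkoxide of the C7 hydroxyl binds the ketone oxygen and methyl should enter anti to the C7 oxygen, on the face away from the pseudo-axial C10 methyl group, giving the cis-diol with the tertiary hydroxyl on the side of the lactone carbonyl, while the neopentyl lactone is the less electrophilic carbonyl at low temperature.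

Step 9
Reactants: 16 (3R,5S,6S,7R)-9-bromo-6,7-dihydroxy-6,10,10-trimethyl-3-(prop-1-en-2-yl)-2-oxaspiro[4.5]dec-8-en-1-one
Product: 17 (3R,5S,6S,7R)-9-bromo-7-(tert-butyldimethylsilyloxy)-6-hydroxy-6,10,10-trimethyl-3-(prop-1-en-2-yl)-2-oxaspiro[4.5]dec-8-en-1-one
Conditions: t-BuMe2SiOTf (1.1 equiv), 2,6-lutidine, CH2Cl2, −78 °C
Reagents that add atoms: tert-butyldimethylsilyl trifluoromethanesulfonate, CC(C)(C)[Si](C)(C)OS(=O)(=O)C(F)(F)F
Why: Silylation with a silyl triflate at −78 °C discriminates the secondary allylic hydroxyl from the tertiary one, and the ether keeps that oxygen from closing a five-membered acetal in step 11.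

Step 10
Reactants: 17 (3R,5S,6S,7R)-9-bromo-7-(tert-butyldimethylsilyloxy)-6-hydroxy-6,10,10-trimethyl-3-(prop-1-en-2-yl)-2-oxaspiro[4.5]dec-8-en-1-one
Product: 18 (3R,5S,6S,7R)-9-bromo-7-(tert-butyldimethylsilyloxy)-6,10,10-trimethyl-3-(prop-1-en-2-yl)-2-oxaspiro[4.5]dec-8-ene-1,6-diol
Conditions: i-Bu2AlH (2.5 equiv), CH2Cl2, −78 °C; aq potassium sodium tartrate
Reagents that add atoms: none
Why: Partial reduction of a lactone with i-Bu2AlH: the tetrahedral aluminium hemiacetal of this hindered lactone should survive at −78 °C and give the lactol (either anomer serves) on work-up, one equivalent of hydride being consumed by the tertiary hydroxyl.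

Step 11
Reactants: 18 (3R,5S,6S,7R)-9-bromo-7-(tert-butyldimethylsilyloxy)-6,10,10-trimethyl-3-(prop-1-en-2-yl)-2-oxaspiro[4.5]dec-8-ene-1,6-diol
Product: 19 (1S,3R,5S,7S,8R)-10-bromo-8-(tert-butyldimethylsilyloxy)-7,11,11-trimethyl-3-(prop-1-en-2-yl)-4,6-dioxatricyclo[5.4.0.0(1,5)]undec-9-ene
Conditions: PPh3, DIAD, THF, 0 °C → rt
Reagents that add atoms: none
Why: Mitsunobu cyclodehydration: the more acidic, less hindered lactol hydroxyl is activated as an anomeric oxyphosphonium ion and the tertiary hydroxyl, held cis on the neighbouring ring carbon, closes the oxetane, the strain being paid for by formation of Ph3P=O; the spiro carbon carries no hydrogen, so no enol ether can form, and the cis ring fusion fixes the acetal configuration.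

Step 12
Reactants: 19 (1S,3R,5S,7S,8R)-10-bromo-8-(tert-butyldimethylsilyloxy)-7,11,11-trimethyl-3-(prop-1-en-2-yl)-4,6-dioxatricyclo[5.4.0.0(1,5)]undec-9-ene
Product: 20 (1S,3R,5S,7S,8R)-10-bromo-7,11,11-trimethyl-3-(prop-1-en-2-yl)-4,6-dioxatricyclo[5.4.0.0(1,5)]undec-9-en-8-ol
Conditions: Bu4NF, THF, 0 °C; aq NH4Cl
Reagents that add atoms: none
Why: Fluoride cleavage of the silyl ether, to which the acetal and the vinylic bromide should be inert.

Step 13
Reactants: 20 (1S,3R,5S,7S,8R)-10-bromo-7,11,11-trimethyl-3-(prop-1-en-2-yl)-4,6-dioxatricyclo[5.4.0.0(1,5)]undec-9-en-8-ol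
Product: 21 (1S,3R,5S,7S,8S)-8,10-dibromo-7,11,11-trimethyl-3-(prop-1-en-2-yl)-4,6-dioxatricyclo[5.4.0.0(1,5)]undec-9-ene
Conditions: CBr4, PPh3, 2,6-lutidine, CH2Cl2, 0 °C
Reagents that add atoms: carbon tetrabromide, BrC(Br)(Br)Br
Why: Appel reaction: the oxyphosphonium ion of the secondary allylic alcohol is displaced by bromide in an SN2 step with inversion, ionisation being disfavoured by the adjacent oxetane oxygen and the vinylic bromine, and SN2' attack by the fully substituted, bromine-bearing alkene terminus.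

**Compound list**

1 | methacrolein (2-methylprop-2-enal) | C=C(C)C=O | starting material
2 | rac-2-(prop-1-en-2-yl)oxirane | C=C(C)C1CO1 | intermediate
3 | (2S)-2-(prop-1-en-2-yl)oxirane | C=C(C)[C@H]1CO1 | intermediate
4 | ethyl acetoacetate (ethyl 3-oxobutanoate) | CCOC(=O)CC(C)=O | starting material
5 | (E)-but-2-enal (crotonaldehyde) | C/C=C/C=O | starting material
6 | ethyl (3S)-2-acetyl-3-methyl-5-oxopentanoate (Michael adduct, C2 epimers, not isolated) | CCOC(=O)C(C(C)=O)[C@@H](C)CC=O | intermediate
7 | ethyl (6S)-6-methyl-2-oxocyclohex-3-ene-1-carboxylate (C1 epimers and enol form) | CCOC(=O)C1C(=O)C=CC[C@@H]1C | intermediate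
8 | ethyl (1S,6S)-1-[(2R)-2-hydroxy-3-methylbut-3-en-1-yl]-6-methyl-2-oxocyclohex-3-ene-1-carboxylate (formed as its sodium alkoxide, not isolated) | CCOC(=O)[C@]1(C[C@@H](O)C(C)=C)C(=O)C=CC[C@@H]1C | intermediate
9 | (3R,5S,10S)-10-methyl-3-(prop-1-en-2-yl)-2-oxaspiro[4.5]dec-7-ene-1,6-dione | C=C(C)[C@H]1C[C@@]2(C(=O)O1)C(=O)C=CC[C@@H]2C | intermediate
10 | (3R,5S,10S)-10-methyl-3-(prop-1-en-2-yl)-6-(trimethylsilyloxy)-2-oxaspiro[4.5]deca-6,8-dien-1-one (not isolated) | C=C(C)[C@H]1C[C@@]2(C(=O)O1)C(O[Si](C)(C)C)=CC=C[C@@H]2C | intermediate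
11 | (3R,5S,10R)-9-bromo-10-methyl-3-(prop-1-en-2-yl)-2-oxaspiro[4.5]dec-7-ene-1,6-dione (C9 epimers) | C=C(C)[C@H]1C[C@@]2(C(=O)O1)C(=O)C=CC(Br)[C@@H]2C | intermediate
12 | (3R,5S,10R)-9-bromo-10-methyl-3-(prop-1-en-2-yl)-6-(trimethylsilyloxy)-2-oxaspiro[4.5]deca-6,8-dien-1-one (not isolated) | C=C(C)[C@H]1C[C@@]2(C(=O)O1)C(O[Si](C)(C)C)=CC=C(Br)[C@@H]2C | intermediate
13 | (3R,5S)-9-bromo-10-methyl-3-(prop-1-en-2-yl)-2-oxaspiro[4.5]deca-7,9-diene-1,6-dione (spiro-lactone bromodienone) | C=C(C)[C@H]1C[C@@]2(C(=O)O1)C(=O)C=CC(Br)=C2C | intermediate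
14 | lithium (3R,5S)-9-bromo-10,10-dimethyl-1-oxo-3-(prop-1-en-2-yl)-2-oxaspiro[4.5]deca-6,8-dien-6-olate (not isolated) | C=C(C)[C@H]1C[C@@]2(C(=O)O1)C(O[Li])=CC=C(Br)C2(C)C | intermediate
15 | (3R,5S,7R)-9-bromo-7-hydroxy-10,10-dimethyl-3-(prop-1-en-2-yl)-2-oxaspiro[4.5]dec-8-ene-1,6-dione | C=C(C)[C@H]1C[C@@]2(C(=O)O1)C(=O)[C@H](O)C=C(Br)C2(C)C | intermediate
16 | (3R,5S,6S,7R)-9-bromo-6,7-dihydroxy-6,10,10-trimethyl-3-(prop-1-en-2-yl)-2-oxaspiro[4.5]dec-8-en-1-one | C=C(C)[C@H]1C[C@@]2(C(=O)O1)[C@](C)(O)[C@H](O)C=C(Br)C2(C)C | intermediate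
17 | (3R,5S,6S,7R)-9-bromo-7-(tert-butyldimethylsilyloxy)-6-hydroxy-6,10,10-trimethyl-3-(prop-1-en-2-yl)-2-oxaspiro[4.5]dec-8-en-1-one | C=C(C)[C@H]1C[C@@]2(C(=O)O1)[C@](C)(O)[C@H](O[Si](C)(C)C(C)(C)C)C=C(Br)C2(C)C | intermediate
18 | (3R,5S,6S,7R)-9-bromo-7-(tert-butyldimethylsilyloxy)-6,10,10-trimethyl-3-(prop-1-en-2-yl)-2-oxaspiro[4.5]dec-8-ene-1,6-diol (lactol, C1 anomers) | C=C(C)[C@H]1C[C@@]2(C(O)O1)[C@](C)(O)[C@H](O[Si](C)(C)C(C)(C)C)C=C(Br)C2(C)C | intermediate
19 | (1S,3R,5S,7S,8R)-10-bromo-8-(tert-butyldimethylsilyloxy)-7,11,11-trimethyl-3-(prop-1-en-2-yl)-4,6-dioxatricyclo[5.4.0.0(1,5)]undec-9-ene | C=C(C)[C@H]1C[C@@]23[C@@H](O1)O[C@]2(C)[C@H](O[Si](C)(C)C(C)(C)C)C=C(Br)C3(C)C | intermediate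
20 | (1S,3R,5S,7S,8R)-10-bromo-7,11,11-trimethyl-3-(prop-1-en-2-yl)-4,6-dioxatricyclo[5.4.0.0(1,5)]undec-9-en-8-ol | C=C(C)[C@H]1C[C@@]23[C@@H](O1)O[C@]2(C)[C@H](O)C=C(Br)C3(C)C | intermediate
21 | (1S,3R,5S,7S,8S)-8,10-dibromo-7,11,11-trimethyl-3-(prop-1-en-2-yl)-4,6-dioxatricyclo[5.4.0.0(1,5)]undec-9-ene (CNP0141320.1) | C=C(C)[C@H]1C[C@@]23[C@@H](O1)O[C@]2(C)[C@@H](Br)C=C(Br)C3(C)C | target

**Step count and risks**

Total step count: 13. Longest linear sequence: 12 steps (steps 1, 2 and 4 to 13, from methacrolein); the branch from ethyl acetoacetate (step 3) joins at step 4.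

Steps most likely to fail:

Step 7. Methyl may be transferred to the unhindered β-carbon (1,4-addition), or not at all to the neopentyl δ-carbon, and the face selectivity of the oxidation may be incomplete. The fallback sets out from 13 and comes back at 15. Compound 13 would be treated with Me3Al and a copper catalyst (Cu(OTf)2 with a phosphoramidite ligand, Et2O, −30 °C), a combination known to add alkyl groups 1,6 to extended cyclic enones and to build quaternary carbons. The aluminium dienolate would be silylated in the flask with Me3SiOTf to give the isolable (3R,5S)-9-bromo-10,10-dimethyl-3-(prop-1-en-2-yl)-6-(trimethylsilyloxy)-2-oxaspiro[4.5]deca-6,8-dien-1-one F1. In a separate operation F1 would be oxidised with the same N-sulfonyloxaziridine (Rubottom-type oxidation of a silyl enol ether) to the α-silyloxy ketone F2, and citric acid in MeOH would then free 15.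

Step 11. The activated anomeric carbon may be intercepted by the hydrazide, or fall back to the lactol, before the strained four-membered ring closes. The fallback sets out from 18 and comes back at 19, and replaces the dehydration by a halide-abstraction glycosylation of the Koenigs–Knorr type. MsCl and Et3N in CH2Cl2 at −40 °C would convert the lactol hydroxyl, which reacts before the tertiary one, into the anomeric chloride F3 (chloride displaces the first-formed mesylate). AgOTf with 2,6-di-tert-butyl-4-methylpyridine and 4 Å molecular sieves at −40 °C would then abstract the chloride, so that the tertiary hydroxyl captures the oxocarbenium ion; precipitation of AgCl makes the closure irreversible and the hindered base keeps the medium non-acidic.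

Step 13. The activated allylic alcohol may ionise (loss of clean inversion), backside attack beside the fully substituted oxetane carbon may be slow, and the acidic phosphonium species may open the oxetane acetal. The fallback sets out from 16 and comes back at 21, and brings in the bromide before the acetal exists, without a silyl group. The secondary hydroxyl of 16 would be mesylated selectively (MsCl, Et3N, CH2Cl2, −40 °C) to the methanesulfonate F4. LiBr in acetone would displace it with inversion (the cis tertiary hydroxyl cannot attack from the rear) to give the bromohydrin lactone F5. i-Bu2AlH at −78 °C would give the bromo lactol F6, and the Mitsunobu closure of step 11 (PPh3, DIAD), which never generates a free alkoxide next to the bromide, would give 21 directly.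

Further compounds
F1 | step 7 | (3R,5S)-9-bromo-10,10-dimethyl-3-(prop-1-en-2-yl)-6-(trimethylsilyloxy)-2-oxaspiro[4.5]deca-6,8-dien-1-one | C=C(C)[C@H]1C[C@@]2(C(=O)O1)C(O[Si](C)(C)C)=CC=C(Br)C2(C)C
F2 | step 7 | (3R,5S,7R)-9-bromo-10,10-dimethyl-3-(prop-1-en-2-yl)-7-(trimethylsilyloxy)-2-oxaspiro[4.5]dec-8-ene-1,6-dione | C=C(C)[C@H]1C[C@@]2(C(=O)O1)C(=O)[C@H](O[Si](C)(C)C)C=C(Br)C2(C)C
F3 | step 11 | (3R,5S,6S,7R)-9-bromo-7-(tert-butyldimethylsilyloxy)-1-chloro-6,10,10-trimethyl-3-(prop-1-en-2-yl)-2-oxaspiro[4.5]dec-8-en-6-ol (anomeric chloride) | C=C(C)[C@H]1C[C@@]2(C(Cl)O1)[C@](C)(O)[C@H](O[Si](C)(C)C(C)(C)C)C=C(Br)C2(C)C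
F4 | step 13 | (3R,5S,6S,7R)-9-bromo-6-hydroxy-6,10,10-trimethyl-1-oxo-3-(prop-1-en-2-yl)-2-oxaspiro[4.5]dec-8-en-7-yl methanesulfonate | C=C(C)[C@H]1C[C@@]2(C(=O)O1)[C@](C)(O)[C@H](OS(C)(=O)=O)C=C(Br)C2(C)C
F5 | step 13 | (3R,5S,6S,7S)-7,9-dibromo-6-hydroxy-6,10,10-trimethyl-3-(prop-1-en-2-yl)-2-oxaspiro[4.5]dec-8-en-1-one | C=C(C)[C@H]1C[C@@]2(C(=O)O1)[C@](C)(O)[C@@H](Br)C=C(Br)C2(C)C
F6 | step 13 | (3R,5S,6S,7S)-7,9-dibromo-6,10,10-trimethyl-3-(prop-1-en-2-yl)-2-oxaspiro[4.5]dec-8-ene-1,6-diol (lactol, C1 anomers) | C=C(C)[C@H]1C[C@@]2(C(O)O1)[C@](C)(O)[C@@H](Br)C=C(Br)C2(C)C
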